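**Assumption:** Morinin L has no stereogenic centre (it is achiral), so "single enantiomer" is taken to mean the single geometric isomer: Z angelate, Z 2‑(acyloxymethyl)but‑2‑enoate (CH3 cis to the ester C=O), E cinnamyl.

## Retrosynthetic overview

1. Target 7 ⇒ angelic acid 6 + primary allylic alcohol 5 (acyl C–O bond, last step, so the isomerisable angelate is exposed to only one mild reaction).
2. Alcohol 5 ⇒ ynoate 4 + formaldehyde + "H–" (new Cu–H syn‑hydro‑hydroxymethylation; forms the C2–CH2O bond and sets the Z trisubstituted alkene).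
3. Ynoate 4 ⇒ but‑2‑ynoic acid 3 + (E)‑3,4‑dimethoxycinnamyl alcohol 2 (ester C–O bond).
4. Alcohol 2 ⇒ methyl (E)‑3,4‑dimethoxycinnamate 1 (ester reduction).
5. No rings are formed; the arene comes intact from 1. Order of bond formation: cinnamyl ester, then C–C/Z‑alkene, then angelate ester.

## Route

**Step 1**
Reactants: 1, methyl (E)‑3‑(3,4‑dimethoxyphenyl)prop‑2‑enoate
Product: 2, (E)‑3‑(3,4‑dimethoxyphenyl)prop‑2‑en‑1‑ol
Conditions: DIBAL‑H (2.5 equiv), CH2Cl2, −78 → 0 °C; Rochelle salt work‑up
Reagents that add atoms: none (hydride only)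
Why: DIBAL‑H 1,2‑reduction of a conjugated ester to the allylic alcohol; the E styrenyl alkene and the aryl methyl ethers are untouched.

**Step 2**
Reactants: 2, (E)‑3‑(3,4‑dimethoxyphenyl)prop‑2‑en‑1‑ol; 3, but‑2‑ynoic acid
Product: 4, (E)‑3‑(3,4‑dimethoxyphenyl)prop‑2‑en‑1‑yl but‑2‑ynoate
Conditions: 3 (1.3 equiv), DCC (1.3 equiv), DMAP (5 mol %), CH2Cl2, −20 → 0 °C
Reagents that add atoms: none beyond reactant 3 (but‑2‑ynoic acid, CC#CC(=O)O)
Why: Steglich esterification of an unhindered primary alcohol; low temperature and low DMAP loading suppress amine addition to the ynoate, and the neutral medium protects the acid‑labile electron‑rich cinnamyl C–O bond.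

**Step 3 (proposed new transformation)**
Reactants: 4, (E)‑3‑(3,4‑dimethoxyphenyl)prop‑2‑en‑1‑yl but‑2‑ynoate
Product: 5, (E)‑3‑(3,4‑dimethoxyphenyl)prop‑2‑en‑1‑yl (Z)‑2‑(hydroxymethyl)but‑2‑enoate (CH3 cis to the ester, CH2OH cis to the vinyl H)
Conditions: Cu(OAc)2 (5 mol %), Xantphos (6 mol %), (EtO)2MeSiH (1.3 equiv, slow addition), CH2O (3 equiv, anhydrous THF solution from cracked paraformaldehyde), THF, −60 → −30 °C; then aq NH4F, 0 °C
Reagents that add atoms: formaldehyde, C=O (the silane contributes only the β‑hydrogen; the O–Si bond is cleaved on work‑up)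
Why: Proposed new method: a catalytic, Z‑selective reductive hydroxymethylation of a 2‑ynoate. L–Cu–H delivers hydride to the ynoate β‑carbon by syn‑hydrocupration, giving an α‑cuprio enoate / copper allenolate; formaldehyde then bonds to Cα on the side of the small β‑H (anti to β‑CH3, the same outcome by retentive C–Cu addition or in‑plane attack on the allenolate), so CH2O ends up cis to H and CH3 cis to the ester (Z); σ‑bond metathesis of the copper alkoxide with the silane regenerates Cu–H. The ynoate is far more reactive toward Cu–H than the α‑branched trisubstituted enoate product, the styrene or the allylic ester, and slow silane addition limits over‑reduction and formaldehyde reduction. The closest known reaction types are the CuH‑catalysed reductive aldol of enoates and allenoates and the stoichiometric hydroalumination–aldol of ynoates.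

**Step 4**
Reactants: 5, (E)‑3‑(3,4‑dimethoxyphenyl)prop‑2‑en‑1‑yl (Z)‑2‑(hydroxymethyl)but‑2‑enoate; 6, angelic acid [(Z)‑2‑methylbut‑2‑enoic acid]
Product: 7, Morinin L, (E)‑3‑(3,4‑dimethoxyphenyl)prop‑2‑en‑1‑yl (Z)‑2‑({[(Z)‑2‑methylbut‑2‑enoyl]oxy}methyl)but‑2‑enoate
Conditions: 6 (1.5 equiv), 2,4,6‑trichlorobenzoyl chloride (1.5 equiv), Et3N (3 equiv), toluene, rt, 1 h; then 5, DMAP (0.2 equiv), 0 °C → rt
Reagents that add atoms: none beyond reactant 6 (angelic acid, C/C=C(/C)C(=O)O)
Why: Yamaguchi esterification; acyl transfer to the unhindered primary allylic alcohol is fast enough to outrun angelate → tiglate isomerisation, and because 5 acts as the nucleophile no allylic (SN2′) manifold is opened that could scramble the Z enoate. No new stereo‑element is formed.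

## Compound list

1 | methyl (E)‑3‑(3,4‑dimethoxyphenyl)prop‑2‑enoate | COC(=O)/C=C/c1ccc(OC)c(OC)c1 | starting material
2 | (E)‑3‑(3,4‑dimethoxyphenyl)prop‑2‑en‑1‑ol | OC/C=C/c1ccc(OC)c(OC)c1 | intermediate
3 | but‑2‑ynoic acid (tetrolic acid) | CC#CC(=O)O | starting material
4 | (E)‑3‑(3,4‑dimethoxyphenyl)prop‑2‑en‑1‑yl but‑2‑ynoate | CC#CC(=O)OC/C=C/c1ccc(OC)c(OC)c1 | intermediate
5 | (E)‑3‑(3,4‑dimethoxyphenyl)prop‑2‑en‑1‑yl (Z)‑2‑(hydroxymethyl)but‑2‑enoate | C/C=C(/CO)C(=O)OC/C=C/c1ccc(OC)c(OC)c1 | intermediate
6 | angelic acid, (Z)‑2‑methylbut‑2‑enoic acid | C/C=C(/C)C(=O)O | starting material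
7 | Morinin L | C/C=C(/C)C(=O)OC/C(=C/C)C(=O)OC/C=C/c1ccc(OC)c(OC)c1 | target

## Summary

Total step count: 4
Longest linear sequence: 4 steps (1 → 2 → 4 → 5 → 7)

Three steps most likely to fail:

1. **Step 3 (proposed new Cu–H reductive hydroxymethylation).** Risks are Cu–H reduction of formaldehyde, simple semireduction to the crotonate, over‑reduction, and erosion of Z/E selectivity.
 Fallback (known chemistry, different disconnection): make (Z)‑2‑iodobut‑2‑en‑1‑ol from crotonaldehyde (I2, K2CO3, cat. DMAP, THF/H2O; then NaBH4) and protect it as the TBS ether. Pd‑catalysed alkoxycarbonylation with alcohol 2 (PdCl2(PPh3)2, CO 1 atm, Et3N, DMF, 50 °C) replaces iodine with retention of vinyl geometry, and TBAF/AcOH then gives 5.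

2. **Step 4 (angeloylation).** Risks are partial angelate → tiglate isomerisation through the activated acyl species and DMAP‑mediated SN2′ scrambling of the product.
 Fallback: reverse the polarity with a Mitsunobu esterification (5, angelic acid, PPh3, DIAD, THF, 0 °C), in which angelate acts only as a nucleophile and no activated angeloyl intermediate is formed.

3. **Step 2 (ynoate esterification).** Risks are N‑acylurea formation, DMAP addition to the ynoate, and ionisation of the electron‑rich cinnamyl alcohol.
 Fallback: Mitsunobu coupling in which alcohol 2 is the electrophile and but‑2‑ynoic acid the nucleophile (PPh3, DIAD, THF, 0 °C), avoiding any activated ynoyl species.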